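Start from amounts, as you would at the board. A flask cannot lose more free nucleophile than it was charged, so the west run, with 1.7 equiv charged and 62.3% target at its last reading, has paid at most C = 2.73 equiv of nucleophile per electrophile reacted.

| setting | north | west | flask |
|---|---|---|---|
| electrophile | 0.50 M | 0.50 M | 0.50 M |
| nucleophile | 2.5 equiv | 1.7 equiv | 2.50 equiv |
| remark | the very flask that is asked about, followed so far | run made earlier |  |
| time |  |  | 6.0 d |

north run (percent of the electrophile charged)

| time / h | electrophile / % | target / % |
|---|---|---|
| 3.00 | 76.0 | 24.4 |
| 8.00 | 55.1 | 44.6 |
| 20.0 | 35.8 | 64.8 |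
| 40.0 | 23.6 | 76.7 |

west run (percent of the electrophile charged)

| time / d | electrophile / % | target / % |
|---|---|---|
| 0.208 | 75.3 | 24.1 |
| 0.417 | 63.8 | 36.2 |
| 1.04 | 48.5 | 51.5 |
| 2.50 | 37.7 | 62.3 |

(standard deviation of a reading: 0.3 percentage points)

* part of the electrophile that has reacted at 6.0 d
* share of free nucleophile in free nucleophile and protonated nucleophile together, at 6.0 d

- a reading or a percentage of target counts all its forms, free or not
- the earlier runs do not show how much of nucleophile is bound; that part of a forecast is a guess

Take that price for the flask of 2.50 equiv. Dividing charge by price gives 91.6%; call it the reach R, the share of the electrophile that the charge pays for at price C.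

But R has no clock in it, so test it on the north run. The gap to R shrank from 27 percentage points at 20.0 h to 15 points at 40.0 h. Carrying that ratio on to 6.0 d, I commit to c = 90.9%. The readings do not show how the lost nucleophile divides among its forms, so I give no number for fr.

The forecast says c = 89.5%, a little below mine, and fr = 9.5%, holding that “nearly one more is bound, probably by the target”. The flask gives c = 91.0% and fr = 16.7%.

    nucleophile + target ⇌ idle adduct, settled at all times (K = 29.0 M⁻¹)
    nucleophile + acid set free ⇌ protonated nucleophile, settled at all times (K = 200 M⁻¹)
    electrophile + nucleophile → acid set free + target (k = 0.0870 M⁻¹ h⁻¹)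
    acid set free → by-product carried off (k = 0.0150 h⁻¹)

In the flask, 57.9% of the electrophile was used by 0.600 d and 84.0% by 3.00 d, while idle adduct rose from 53.4% to 64.5% and free nucleophile fell to 9.12% of its charge; acid set free kept turning into by-product carried off, 0.0333 M by 6.00 d, and at 6.0 d c stood 0.60 points below R. A neighbour flask charged with 1.50 equiv has R = 54.9% yet reached 66.8%, having lost 2.16 equiv of free nucleophile per electrophile, with idle adduct at 30.2%.

The readings are simulated on assumed constants, and the scatter is random.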